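# Proposed total synthesis of epicatechin-(4β→8)-catechin-(4α→8)-catechin 3-O-[(1S)-1-hydroxy-6-oxocyclohex-2-ene-1-carboxylate] (37)

## The problem

The target 37 is a linear B-type procyanidin trimer, epicatechin-(4β→8)-catechin-(4α→8)-catechin, whose terminal catechin carries on O3 the (1S)-1-hydroxy-6-oxocyclohex-2-ene-1-carbonyl group. Three flavan units must be joined through two C4–C8 diarylmethine bonds, each with one regiochemistry (C8, not C6) and one C4 configuration, on rings that are nucleophilic at several carbons. Of the nine stereocentres, four (C2 and C3 of the top and bottom units) come with (−)-epicatechin and (+)-catechin, whereas C2, C3 and C4 of the middle unit, C4 of the top unit and the quaternary C1 of the acyl group have to be made. Within a flavan unit the C3 oxygen substituent steers reaction at C4 to the trans side, so C3 can control both interflavan centres; the acyl C1 has no neighbour to control it and needs reagent control. The acyl group is the fragile part: it is an α-hydroxy-β-keto ester with a β,γ double bond, its parent acid is a β-keto acid that loses CO2, the ester is cleaved by base, and the alkene rules out hydrogenolysis once it is in place. The free polyphenol is air-sensitive, above all at its three catechols, and the interflavan bonds are cleaved by strong acid. The enabling feature is that C4 of the middle unit is a diarylmethine carbon between C8 of the bottom ring A (2,4,6-trioxygenated, able to stabilise a C4 cation) and C4a of its own ring A, a phloroglucinol ether tied to C2 through O1; the C4–C4a bond and ring C of the middle unit can therefore be closed from an acyclic C4 carbinol by intramolecular Friedel–Crafts alkylation.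

## Retrosynthesis

**37 ⇒ 36 ⇒ 27 + 34.** The last bonds broken are the sixteen O–Si bonds of 36, then the ester C–O bond between O3 of the bottom unit and the acyl carbon, giving trimer alcohol 27 and acid 34 (joined through mixed anhydride 35). Acylation comes last among the bond-forming steps because the acyl group tolerates neither the aryllithium nor the hydrogenolysis used earlier. Acid 34 carries the ketone as its triethylsilyl enol ether, so it is not a β-keto acid and cannot decarboxylate through the cyclic pathway. Fluoride in the last step returns the ketone together with all hydroxyl groups, so no separate unmasking is spent on the trimer. The forward step must join a hindered secondary alcohol with an α-quaternary acid.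

**27 ⇒ 26 ⇒ 23 ⇒ 22.** The twelve aryl O–Si bonds of 27 are cut in two sets of six. The catechol silyl ethers go first, back to hexaphenol 26; the ring A silyl ethers follow, back to dodecaphenol 23, whose three catechols are masked in passing as the cyclic phenylboronates 24 and 25. Staging is preferred to one twelve-fold silylation for two reasons: the catechols, the part of a free procyanidin that oxidises under base, are capped as soon as the benzyl groups are gone, and the slow phenols beside the interflavan bonds can be driven to completion on a defined, purifiable compound. Polyphenol 23 is traced to the benzyl-protected, bromine-capped trimer 22. Benzyl ethers carry the assembly for three reasons: aryl silyl ethers do not survive the phenoxide and hydride bases of steps 4 and 9, alkoxy-substituted rings are better π-nucleophiles than silyloxy-substituted ones in steps 12 and 17, and an aryllithium next to a silyloxy group can suffer O→C silyl migration. One hydrogenolysis removes all benzyl groups and the bromine. The forward silylations must take the phenols and leave the hindered O3–H of the bottom unit, while O3 of the top and middle units stay as TBS ethers from earlier steps.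

**22 ⇒ 16 + 21.** The top interflavan bond, C4(top)–C8(middle), is cut to dimer 16 and the C4-activated epicatechin 21. Adding the top unit last keeps the route convergent and lets the natural epicatechin carry its own stereocentres. The bromine at C8 of 21 stops the electrophile from condensing with itself, so the valuable dimer need not be used in excess. The forward reaction must choose C8 of the middle unit over the two C6 positions and deliver the 4β configuration.

**16 ⇒ 15 (key disconnection).** The C4–C4a bond of the middle unit is cut, opening ring C to carbinol 15, in which the ring A precursor hangs on C2 through O1. Compared with the classical C4–C8 cut, this places the 4→8 bond in an earlier step where its regiochemistry is fixed by a bromine atom, and leaves only the C4 configuration to the ring closure. The precursor is acyclic and both carbinol epimers converge on one cation. The forward reaction must ionise the carbinol only, close the six-membered ring and set C4 trans to O3.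

**15 ⇒ 13 + 9.** The C4–C8 bond is cut to the 8-bromo bottom unit 13 (through aryllithium 14) and aldehyde 9. An aryllithium addition is chosen over a Friedel–Crafts hydroxyalkylation because C8 is then defined by the bromination and cannot drift to C6. The forward step is a 1,2-addition to an α-silyloxy aldehyde whose stereochemical outcome does not matter.

**9 ⇒ 8 ⇒ 7 ⇒ 6 ⇒ 4 + 5; 4 ⇒ 3 ⇒ 2 ⇒ 1.** Aldehyde 9 goes back through alcohol 8 and bis-silyl ether 7 to diol 6. The benzylic C–O bond of 6 is cut to epoxy alcohol 4 and 3,5-bis(benzyloxy)phenol 5, which supplies ring A of the middle unit ready-made. Epoxide 4 comes from allylic alcohol 3, ester 2 and caffeic acid 1. One Sharpless epoxidation sets both carbons; inversion at the benzylic carbon by the phenoxide gives the anti relationship that becomes 2,3-trans. The forward opening must occur at C3 with clean inversion.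

**13 ⇒ 12 ⇒ 11 ⇒ 10; 21 ⇒ 20 ⇒ 19 ⇒ 18 ⇒ 17.** The bottom and top units are traced to (+)-catechin 10 and (−)-epicatechin 17 by removing bromine, the C4 leaving group and the protecting groups. These are short, known sequences; they ask for C8-selective bromination and C4-selective benzylic oxidation.

**34 ⇒ 33 ⇒ 32 ⇒ 31 ⇒ 29 ⇒ 28.** Acid 34 comes from allyl ester 33, which comes from hydroxy keto ester 32 by silylation of the alcohol and the ketone enol. The C1–O bond of 32 is cut to β-keto ester 31, which comes from the Birch product 29 of 2-methoxybenzoic acid 28 (through enol ether 30). The ring, the ketone and the β,γ double bond all come from one dearomatisation. The only stereocentre is set by catalytic asymmetric α-hydroxylation of a cyclic β-keto ester with fixed enol geometry.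

## Roads not taken

**Alternative 1:** The cut runs through ring A of the middle unit, which is unravelled to the linear 3,5,7-trioxo ester A2. In the forward sense, base folds A2 by a Claisen condensation (C6 onto the ester carbon) and aromatisation to chalcone A1, as chalcone synthase does.
- Merits: the 5,7-oxygenation pattern is automatic, the chemistry from a chalcone to a flavan C4 electrophile is old and robust, and no organometallic step or sensitive epoxide is involved.
- Weak points: a free triketo ester also folds by aldol and lactonisation modes, so the Claisen mode must be enforced. The key step sets none of the nine stereocentres, so C2, C3 and C4 of the middle unit remain to be made by asymmetric chalcone chemistry. The ring it builds can be bought ready-made, here as 5. Both interflavan bonds would still be made by intermolecular cation couplings, with their C6/C8 and 4α/4β questions.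
- Comparison: in scale-up and reliability of individual steps this road is at least as good as the chosen one. The chosen plan sets against it that one Sharpless epoxidation fixes C2 and C3, that the 4→8 regiochemistry is fixed by a bromine atom and not by relative nucleophilicity, and that step 12 closes a ring and sets C4 instead of assembling an aromatic ring.

**Alternative 2:** The cut is inside the acyl group: the C6 ketone is traced to an epoxide, and the epoxide to one of the two diastereotopic double bonds of the dienol ester A4. The forward key step is a hydroxyl-directed epoxidation with VO(OiPr)3, a chiral bishydroxamic acid and tBuOOH, giving the syn epoxy alcohol A3 and thereby defining C1; isomerisation of the epoxide to the ketone would follow.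
- Merits: the acid needed for A4 is symmetric, achiral and not a β-keto acid, so esterification is unproblematic. C1 is set by a catalyst acting through a directing group with a predictable sense, which is better founded than the hydroxylation of step 23, whose sense must be found by experiment.
- Weak points: tertiary, doubly allylic alcohols are poor substrates for directed epoxidation, and A4 is an arene hydrate that aromatises with loss of water under acid. The catalyst must select between diastereotopic alkenes on a substrate whose own chirality is remote. The epoxide-to-ketone step must shift hydride from C6 to C5 without opening toward the allylic position. Because the sequence runs on a monomeric catechin ester, the trimer must then be assembled around the finished acyl group; this excludes hydrogenolysis and aryllithium chemistry and forces silyl protection of every phenol through both interflavan couplings.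
- Comparison: for the acyl stereocentre alone this road is the more elegant. The chosen plan answers with a separately prepared acid 34, attached convergently to 27 in the penultimate step, so the most fragile group never meets the Lewis acids of steps 12 and 17.

**Alternative 3:** The cut is the C1–C2 bond of the cyclohexenone: an α-ketol rearrangement is read backwards to the cyclopentenyl α-keto ester A6. Forward, Cu(OTf)2 chelates the two carbonyl oxygens of A6, the alkenyl ring carbon migrates from the carbinol carbon to the keto carbon, and ring expansion gives hydroxy keto ester A5, with quaternary carbinol and ring ketone created together.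
- Merits: one step forms the ring, the ketone and the stereocentre; no oxidant is needed and the β-keto acid problem never arises. In step count for the acyl part it beats the five steps to 34.
- Weak points: ketol rearrangements are reversible and the position of the equilibrium is not guaranteed. The alkenyl group must migrate in preference to the ring CH2. The configuration of the new centre depends on a chiral ligand on copper working against the stereochemistry of the carbinol in A6. A6 itself, a tertiary allylic alcohol next to a 1,2-dicarbonyl, needs a multistep preparation on the catechin ester. As in alternative 2, the acyl group is present during trimer assembly.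
- Comparison: shorter on paper and more atom-economical. The chosen plan sets against it that each step to 34 belongs to a reaction type with broad precedent, and that an error in the acyl stereochemistry would be found on a small molecule, not on a catechin ester.

Key step: step 12

## Route

Remark 1: flavan numbering is used; the top unit is the epicatechin unit, the middle unit the central catechin unit, the bottom unit the catechin unit that carries the ester; TBS = tert-butyldimethylsilyl, TES = triethylsilyl.

Remark 2 (assumption): the two pseudoenantiomeric dihydro cinchona alkaloids give opposite senses of induction in step 23. The route is written for the 1S-selective one.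

Step 1
Reactants: 1 caffeic acid
Product: 2 benzyl (E)-3-[3,4-bis(benzyloxy)phenyl]prop-2-enoate
Conditions: BnBr (3.5 equiv), K2CO3, DMF, 60 °C
Reagents that add atoms: benzyl bromide, BrCc1ccccc1
Why: Williamson O-alkylation of both phenols and the carboxylate in one operation; the benzyl ester is the handle for the reduction that follows.

Step 2
Reactants: 2 benzyl (E)-3-[3,4-bis(benzyloxy)phenyl]prop-2-enoate
Product: 3 (E)-3-[3,4-bis(benzyloxy)phenyl]prop-2-en-1-ol
Conditions: iBu2AlH (3 equiv), CH2Cl2, −78 °C → 0 °C; aq. potassium sodium tartrate work-up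
Reagents that add atoms: none
Why: 1,2-Reduction of an α,β-unsaturated ester to the allylic alcohol with diisobutylaluminium hydride; the E alkene is untouched.

Step 3
Reactants: 3 (E)-3-[3,4-bis(benzyloxy)phenyl]prop-2-en-1-ol
Product: 4 [(2S,3S)-3-[3,4-bis(benzyloxy)phenyl]oxiran-2-yl]methanol
Conditions: Ti(OiPr)4 (10 mol %), L-(+)-diethyl tartrate (12 mol %), t-BuOOH, 4 Å MS, CH2Cl2, −20 °C
Reagents that add atoms: tert-butyl hydroperoxide, CC(C)(C)OO
Why: Sharpless asymmetric epoxidation of a primary E-allylic alcohol; the L-tartrate complex delivers oxygen to the face that gives the (2S,3S)-epoxide, fixing the future C3 of the middle unit directly and the future C2 after inversion. Catalytic loading with sieves and a non-acidic work-up should protect the electron-rich benzylic epoxide.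

Step 4
Reactants: 4 [(2S,3S)-3-[3,4-bis(benzyloxy)phenyl]oxiran-2-yl]methanol; 5 3,5-bis(benzyloxy)phenol
Product: 6 (2S,3R)-3-[3,4-bis(benzyloxy)phenyl]-3-[3,5-bis(benzyloxy)phenoxy]propane-1,2-diol
Conditions: Cs2CO3 (0.3 equiv), DMF, 50 °C
Reagents that add atoms: none
Why: Phenoxide opening of a 3-aryl-2,3-epoxy alcohol at the activated benzylic carbon (SN2), the reaction type used for 3-aryloxy-3-arylpropane-1,2-diols; inversion at C3 turns the trans-epoxide into the anti aryloxy alcohol needed for a 2,3-trans flavan. Carbonate in DMF favours O- over C-alkylation and is too weak a base to start epoxide migration.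

Step 5
Reactants: 6 (2S,3R)-3-[3,4-bis(benzyloxy)phenyl]-3-[3,5-bis(benzyloxy)phenoxy]propane-1,2-diol
Product: 7 (2S,3R)-3-[3,4-bis(benzyloxy)phenyl]-3-[3,5-bis(benzyloxy)phenoxy]-1,2-bis(tert-butyldimethylsilyloxy)propane
Conditions: TBSOTf (2.5 equiv), 2,6-lutidine, CH2Cl2, −78 °C → 0 °C
Reagents that add atoms: tert-butyldimethylsilyl trifluoromethanesulfonate, CC(C)(C)[Si](C)(C)OS(=O)(=O)C(F)(F)F
Why: Silylation of both hydroxyls with the silyl triflate; the secondary TBS ether is the lasting protection of O3 of the middle unit.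

Step 6
Reactants: 7 (2S,3R)-3-[3,4-bis(benzyloxy)phenyl]-3-[3,5-bis(benzyloxy)phenoxy]-1,2-bis(tert-butyldimethylsilyloxy)propane
Product: 8 (2S,3R)-3-[3,4-bis(benzyloxy)phenyl]-3-[3,5-bis(benzyloxy)phenoxy]-2-(tert-butyldimethylsilyloxy)propan-1-ol
Conditions: HF·pyridine, pyridine, THF, 0 °C
Reagents that add atoms: none
Why: Selective desilylation: buffered HF·pyridine cleaves a primary TBS ether much faster than a hindered secondary one, and the buffered medium should leave the acid-sensitive benzylic aryl ether alone.

Step 7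
Reactants: 8 (2S,3R)-3-[3,4-bis(benzyloxy)phenyl]-3-[3,5-bis(benzyloxy)phenoxy]-2-(tert-butyldimethylsilyloxy)propan-1-ol
Product: 9 (2R,3R)-3-[3,4-bis(benzyloxy)phenyl]-3-[3,5-bis(benzyloxy)phenoxy]-2-(tert-butyldimethylsilyloxy)propanal
Conditions: Dess–Martin periodinane, CH2Cl2, 0 °C → rt
Reagents that add atoms: none
Why: Dess–Martin oxidation of a primary alcohol under near-neutral conditions, which should not epimerise the α-silyloxy aldehyde; the descriptor at C2 changes only because the priorities change. The aldehyde is used at once.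

Step 8
Reactants: 10 (+)-catechin
Product: 11 5,7,3',4'-tetra-O-benzyl-(+)-catechin
Conditions: BnBr (4.4 equiv), K2CO3, DMF, 0 °C → rt
Reagents that add atoms: benzyl bromide, BrCc1ccccc1
Why: Williamson ether synthesis on the four phenols; the much less acidic secondary 3-OH is not alkylated under carbonate conditions.

Step 9
Reactants: 11 5,7,3',4'-tetra-O-benzyl-(+)-catechin
Product: 12 3,5,7,3',4'-penta-O-benzyl-(+)-catechin
Conditions: NaH, BnBr, DMF, 0 °C → rt
Reagents that add atoms: benzyl bromide, BrCc1ccccc1
Why: Williamson alkylation of the C3 alkoxide; with all phenols already etherified no quinone methide can form, so C2 should not epimerise.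

Step 10
Reactants: 12 3,5,7,3',4'-penta-O-benzyl-(+)-catechin
Product: 13 8-bromo-3,5,7,3',4'-penta-O-benzyl-(+)-catechin
Conditions: N-bromosuccinimide (1.0 equiv), CH2Cl2, −78 °C → rt
Reagents that add atoms: N-bromosuccinimide, O=C1CCC(=O)N1Br
Why: Electrophilic aromatic bromination; in benzyl-protected flavan-3-ols C8 is the most nucleophilic and least hindered ring A position, so monobromination should go there.

Step 11
Reactants: 13 8-bromo-3,5,7,3',4'-penta-O-benzyl-(+)-catechin; 9 (2R,3R)-3-[3,4-bis(benzyloxy)phenyl]-3-[3,5-bis(benzyloxy)phenoxy]-2-(tert-butyldimethylsilyloxy)propanal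
Product: 15 8-[(2S,3R)-3-[3,4-bis(benzyloxy)phenyl]-3-[3,5-bis(benzyloxy)phenoxy]-1-hydroxy-2-(tert-butyldimethylsilyloxy)propyl]-3,5,7,3',4'-penta-O-benzylcatechin (both C1 carbinol epimers), via 8-lithio-3,5,7,3',4'-penta-O-benzylcatechin 14 (not isolated)
Conditions: t-BuLi (2.0 equiv), THF, −78 °C; then 9, −78 °C; H2O quench
Reagents that add atoms: none
Why: Bromine–lithium exchange at C8 and 1,2-addition of the aryllithium to the aldehyde, as used for C8 functionalisation of benzylated catechins; this makes the C4–C8 bond with unambiguous regiochemistry. The new carbinol centre need not be controlled because both epimers give the same cation in step 12; low temperature should keep α-deprotonation of the aldehyde in check.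

Step 12
Reactants: 15 8-[(2S,3R)-3-[3,4-bis(benzyloxy)phenyl]-3-[3,5-bis(benzyloxy)phenoxy]-1-hydroxy-2-(tert-butyldimethylsilyloxy)propyl]-3,5,7,3',4'-penta-O-benzylcatechin
Product: 16 [5,7,3',4'-tetra-O-benzyl-3-O-TBS-catechin]-(4α→8)-[3,5,7,3',4'-penta-O-benzylcatechin]
Conditions: Sc(OTf)3 (10 mol %), 4 Å MS, CH2Cl2, −40 °C → 0 °C
Reagents that add atoms: none
Why: Sc(OTf)3 ionises the secondary benzylic carbinol of either epimer of 15 to one cation, delocalised into the 2,4,6-trioxygenated ring A of the bottom unit; the ortho carbon of the O1-tethered 3,5-bis(benzyloxy)phenyl ether attacks it and loss of a proton restores aromaticity, forming C4–C4a. The closest known reaction type is the acid-mediated intramolecular Friedel–Crafts alkylation of aryl ethers by benzhydryl-type cations that gives 4-arylchromans, and, intermolecularly, the C4-cation arylation by which procyanidin interflavan bonds are made. Ring C closes in a 6-exo-trig mode with respect to the cationic carbon (its partial double bond to C8 of the bottom unit stays outside the new ring) through a chair-like transition state. The new C4 stereocentre is controlled by C3: allylic 1,3-strain should hold the C3–H bond in the plane of the cation beside the flanking ortho substituents of the bottom aryl group, the tether reaches the cation from the face that carries C2 (anti to the C3 silyloxy group), and H3 and H4 end up antiperiplanar, which is the 2,3-trans-3,4-trans isomer with all three substituents equatorial. If the closure is reversible, the same isomer is also the thermodynamic one. Regioselectivity is secured because the two ortho carbons of the aryl ether are equivalent and the para carbon cannot reach C4, and because five-membered closure onto ring B is geometrically disfavoured and ring B is far less nucleophilic. Chemoselectivity (ionisation of the carbinol and not of the benzylic C2–O aryl ether, no 1,2-hydride shift toward a C3 ketone) should follow from the much greater stability of the trioxygenated benzylic cation, the low temperature and the high effective molarity of the tethered arene; C2 and C3 are not touched.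

Step 13
Reactants: 17 (−)-epicatechin
Product: 18 5,7,3',4'-tetra-O-benzyl-(−)-epicatechin
Conditions: BnBr (4.4 equiv), K2CO3, DMF, 0 °C → rt
Reagents that add atoms: benzyl bromide, BrCc1ccccc1
Why: Williamson ether synthesis on the four phenols, leaving the axial secondary 3-OH free.

Step 14
Reactants: 18 5,7,3',4'-tetra-O-benzyl-(−)-epicatechin
Product: 19 5,7,3',4'-tetra-O-benzyl-3-O-TBS-epicatechin
Conditions: TBSOTf, 2,6-lutidine, CH2Cl2, 0 °C
Reagents that add atoms: tert-butyldimethylsilyl trifluoromethanesulfonate, CC(C)(C)[Si](C)(C)OS(=O)(=O)C(F)(F)F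
Why: Silylation of the hindered axial alcohol with the silyl triflate; the bulky 3-O-TBS group later shields the α face of the C4 cation and survives hydrogenolysis.

Step 15
Reactants: 19 5,7,3',4'-tetra-O-benzyl-3-O-TBS-epicatechin
Product: 20 8-bromo-5,7,3',4'-tetra-O-benzyl-3-O-TBS-epicatechin
Conditions: N-bromosuccinimide (1.0 equiv), CH2Cl2, −78 °C → rt
Reagents that add atoms: N-bromosuccinimide, O=C1CCC(=O)N1Br
Why: Electrophilic aromatic bromination at C8, as in step 10; the bromine blocks the nucleophilic position of the future electrophile so that it cannot condense with itself.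

Step 16
Reactants: 20 8-bromo-5,7,3',4'-tetra-O-benzyl-3-O-TBS-epicatechin
Product: 21 8-bromo-4β-(2-ethoxyethoxy)-5,7,3',4'-tetra-O-benzyl-3-O-TBS-epicatechin
Conditions: 2,3-dichloro-5,6-dicyano-1,4-benzoquinone (2 equiv), 2-ethoxyethanol, CH2Cl2, rt
Reagents that add atoms: 2-ethoxyethanol, CCOCCO
Why: Benzylic C4 oxidation of a protected flavan-3-ol by hydride abstraction with the quinone and capture of the cation by the alcohol, the standard entry to C4 electrophiles; the alcohol should add anti to the 3-O-TBS group (4β), although either C4 epimer would serve because both ionise to the same cation.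

Step 17
Reactants: 16 [5,7,3',4'-tetra-O-benzyl-3-O-TBS-catechin]-(4α→8)-[3,5,7,3',4'-penta-O-benzylcatechin]; 21 8-bromo-4β-(2-ethoxyethoxy)-5,7,3',4'-tetra-O-benzyl-3-O-TBS-epicatechin
Product: 22 [8-bromo-5,7,3',4'-tetra-O-benzyl-3-O-TBS-epicatechin]-(4β→8)-[5,7,3',4'-tetra-O-benzyl-3-O-TBS-catechin]-(4α→8)-[3,5,7,3',4'-penta-O-benzylcatechin]
Conditions: TMSOTf (0.2 equiv), CH2Cl2, −78 °C → −40 °C; Et3N quench
Reagents that add atoms: none
Why: Lewis-acid-mediated interflavan coupling (Friedel–Crafts alkylation by the C4 cation of 21), the reaction type by which benzylated procyanidin trimers are made from a dimeric nucleophile and a monomeric electrophile. C8 of the middle unit is the most nucleophilic free position of 16 (the two C6 positions are flanked by two benzyloxy groups), and attack anti to the 3-O-TBS and 2-aryl groups of the epicatechin cation sets 4β; the bromine of 21 rules out self-condensation.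

Step 18
Reactants: 22 [8-bromo-5,7,3',4'-tetra-O-benzyl-3-O-TBS-epicatechin]-(4β→8)-[5,7,3',4'-tetra-O-benzyl-3-O-TBS-catechin]-(4α→8)-[3,5,7,3',4'-penta-O-benzylcatechin]
Product: 23 [3-O-TBS-epicatechin]-(4β→8)-[3-O-TBS-catechin]-(4α→8)-catechin
Conditions: H2 (1 atm), Pd(OH)2/C, Et3N (1.1 equiv), THF–MeOH, rt
Reagents that add atoms: none
Why: Catalytic hydrogenolysis removes the thirteen benzyl ethers and the C8 bromine in one operation, as is routine at the end of procyanidin syntheses; the secondary TBS ethers, the cyclic benzylic C2–O1 bonds and the interflavan bonds should survive, and Et3N takes up the HBr.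

Step 19
Reactants: 23 [3-O-TBS-epicatechin]-(4β→8)-[3-O-TBS-catechin]-(4α→8)-catechin
Product: 26 [5,7-di-O-TBS-3-O-TBS-epicatechin]-(4β→8)-[5,7-di-O-TBS-3-O-TBS-catechin]-(4α→8)-[5,7-di-O-TBS-catechin] (three catechols free; 3-OH of the bottom unit free), via catechol tris(phenylboronate) 24 (not isolated), via hexasilylated tris(phenylboronate) 25 (not isolated)
Conditions: PhB(OH)2 (3.2 equiv), 4 Å MS, THF, rt; then TBSCl (7 equiv), imidazole, DMF, 0 °C → rt; then pinacol (4 equiv), THF, rt; under argon
Reagents that add atoms: tert-butyldimethylsilyl chloride, CC(C)(C)[Si](C)(C)Cl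
Why: Transient boronate masking: phenylboronic acid condenses reversibly and selectively with the three 1,2-diphenols to five-membered cyclic boronates, the device long used to mask cis-diols and catechols while other hydroxyls are acylated or silylated; TBSCl/imidazole then silylates the six ring A phenols, and pinacol takes the boron off as the more stable pinacol ester. The masking keeps the oxidation-prone catechols capped from the moment the benzyl groups are gone and gives a defined hexasilyl compound on which completeness at the hindered phenols beside the interflavan bonds can be checked; the hindered secondary 3-OH of the bottom unit reacts far more slowly than any phenol.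

Step 20
Reactants: 26 [5,7-di-O-TBS-3-O-TBS-epicatechin]-(4β→8)-[5,7-di-O-TBS-3-O-TBS-catechin]-(4α→8)-[5,7-di-O-TBS-catechin]
Product: 27 [5,7,3',4'-tetra-O-TBS-3-O-TBS-epicatechin]-(4β→8)-[5,7,3',4'-tetra-O-TBS-3-O-TBS-catechin]-(4α→8)-[5,7,3',4'-tetra-O-TBS-catechin] (3-OH of the bottom unit free)
Conditions: TBSCl (7 equiv), imidazole, DMF, 0 °C → rt, under argon
Reagents that add atoms: tert-butyldimethylsilyl chloride, CC(C)(C)[Si](C)(C)Cl
Why: Chemoselective silylation of the six catechol hydroxyls: phenols react with TBSCl/imidazole far faster than the hindered secondary C3 hydroxyl of a flavan, the selectivity on which the usual preparation of phenol-silylated catechin with free 3-OH rests; the only hydroxyl left is O3–H of the bottom unit.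

Step 21
Reactants: 28 2-methoxybenzoic acid
Product: 29 2-methoxycyclohexa-2,5-diene-1-carboxylic acid (racemic)
Conditions: Li, NH3(l)–THF, t-BuOH, −78 °C; NH4Cl quench
Reagents that add atoms: none
Why: Birch reduction of a benzoic acid gives the 1,4-dihydro acid, with the carboxylate-bearing carbon and the para carbon protonated; the methoxy-bearing double bond remains as an enol ether, that is, a masked ketone.

Step 22
Reactants: 29 2-methoxycyclohexa-2,5-diene-1-carboxylic acid
Product: 31 allyl 6-oxocyclohex-2-ene-1-carboxylate (racemic keto–enol mixture), via allyl 2-methoxycyclohexa-2,5-diene-1-carboxylate 30 (not isolated)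
Conditions: allyl bromide, K2CO3, DMF, rt; then 1 M HCl, THF, 0 °C
Reagents that add atoms: allyl bromide, C=CCBr; water, O
Why: Carboxylate alkylation followed by mild acid hydrolysis of the enol ether to the β-keto ester; esterifying before hydrolysis avoids the free β-keto acid, and the allyl ester can later be removed without acid or base.

Step 23
Reactants: 31 allyl 6-oxocyclohex-2-ene-1-carboxylate
Product: 32 allyl (1S)-1-hydroxy-6-oxocyclohex-2-ene-1-carboxylate
Conditions: dihydroquinine or dihydroquinidine (20 mol %, whichever gives (1S)-32), cumene hydroperoxide (1.2 equiv), CH2Br2, rt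
Reagents that add atoms: cumene hydroperoxide, CC(C)(OO)c1ccccc1
Why: Organocatalytic enantioselective α-hydroxylation of a cyclic β-keto ester: the alkaloid forms a chiral ion pair with the fixed-geometry enolate and the hydroperoxide transfers oxygen to one face, setting the quaternary C1 by catalyst control. The weakly basic conditions should not move the β,γ double bond into conjugation, and residual minor enantiomer would end as a separable diastereomer after step 26.

Step 24
Reactants: 32 allyl (1S)-1-hydroxy-6-oxocyclohex-2-ene-1-carboxylate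
Product: 33 allyl (1S)-1,6-bis(triethylsilyloxy)cyclohexa-2,5-diene-1-carboxylate
Conditions: TESOTf (2.5 equiv), Et3N, CH2Cl2, −78 °C → 0 °C
Reagents that add atoms: triethylsilyl trifluoromethanesulfonate, CC[Si](CC)(CC)OS(=O)(=O)C(F)(F)F
Why: O-Silylation of the tertiary alcohol and soft enolisation–silylation of the ketone, which can enolise only toward C5; turning the ketone into a silyl enol ether removes the β-keto function, so the derived acid cannot decarboxylate through the cyclic pathway. C1 is not affected, and the diene cannot aromatise without ionising the C1–O bond, which the ester group on the same carbon disfavours.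

Step 25
Reactants: 33 allyl (1S)-1,6-bis(triethylsilyloxy)cyclohexa-2,5-diene-1-carboxylate
Product: 34 (1S)-1,6-bis(triethylsilyloxy)cyclohexa-2,5-diene-1-carboxylic acid (used at once as its triethylammonium salt)
Conditions: Pd(PPh3)4 (5 mol %), HCO2H–Et3N, THF, rt
Reagents that add atoms: none
Why: Palladium-catalysed reductive deallylation: zerovalent palladium ionises the allyl ester and formate reduces the allyl fragment to propene, so the acid is freed under buffered, non-hydrolytic conditions that a silyl enol ether should tolerate.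

Step 26
Reactants: 34 (1S)-1,6-bis(triethylsilyloxy)cyclohexa-2,5-diene-1-carboxylic acid; 27 trimer with free 3-OH on the bottom unit
Product: 36 ester of 27 at O3 of the bottom unit with the (1S)-1,6-bis(triethylsilyloxy)cyclohexa-2,5-diene-1-carbonyl group, via mixed anhydride 35 (not isolated)
Conditions: 2,4,6-trichlorobenzoyl chloride, Et3N, toluene, rt; then 27, DMAP, rt → 40 °C
Reagents that add atoms: none
Why: Yamaguchi esterification: the carboxylate gives the mixed anhydride, DMAP forms the acylpyridinium ion and the secondary alcohol attacks it; the acid has no α-hydrogen, so no ketene can form, and only the acyl C–O bond is made, so C3 of the bottom unit and C1 of the acid keep their configurations.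

Step 27
Reactants: 36 ester of 27 with the (1S)-1,6-bis(triethylsilyloxy)cyclohexa-2,5-diene-1-carbonyl group
Product: 37 epicatechin-(4β→8)-catechin-(4α→8)-catechin 3-O-[(1S)-1-hydroxy-6-oxocyclohex-2-ene-1-carboxylate] (ester on the bottom unit)
Conditions: HF·pyridine, pyridine, THF, 0 °C → rt, under argon
Reagents that add atoms: none
Why: Global fluoride-mediated desilylation under buffered acidic conditions: the twelve aryl and two alkyl TBS ethers and the tertiary TES ether are cleaved, and the TES enol ether gives the enol, which tautomerises to the C6 ketone. The base-labile ester, the acid-labile interflavan bonds and the oxidisable catechols should survive the non-basic, non-oxidising medium.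

## Compound list

1 | caffeic acid | OC(=O)/C=C/c1ccc(O)c(O)c1 | starting material
2 | benzyl (E)-3-[3,4-bis(benzyloxy)phenyl]prop-2-enoate | O=C(OCc1ccccc1)/C=C/c1ccc(OCc2ccccc2)c(OCc2ccccc2)c1 | intermediate
3 | (E)-3-[3,4-bis(benzyloxy)phenyl]prop-2-en-1-ol | OC/C=C/c1ccc(OCc2ccccc2)c(OCc2ccccc2)c1 | intermediate
4 | [(2S,3S)-3-[3,4-bis(benzyloxy)phenyl]oxiran-2-yl]methanol | OC[C@@H]1O[C@H]1c1ccc(OCc2ccccc2)c(OCc2ccccc2)c1 | intermediate
5 | 3,5-bis(benzyloxy)phenol | Oc1cc(OCc2ccccc2)cc(OCc2ccccc2)c1 | starting material
6 | (2S,3R)-3-[3,4-bis(benzyloxy)phenyl]-3-[3,5-bis(benzyloxy)phenoxy]propane-1,2-diol | OC[C@H](O)[C@@H](c1ccc(OCc2ccccc2)c(OCc2ccccc2)c1)Oc1cc(OCc2ccccc2)cc(OCc2ccccc2)c1 | intermediate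
7 | (2S,3R)-3-[3,4-bis(benzyloxy)phenyl]-3-[3,5-bis(benzyloxy)phenoxy]-1,2-bis(tert-butyldimethylsilyloxy)propane | CC(C)(C)[Si](C)(C)OC[C@H](O[Si](C)(C)C(C)(C)C)[C@@H](c1ccc(OCc2ccccc2)c(OCc2ccccc2)c1)Oc1cc(OCc2ccccc2)cc(OCc2ccccc2)c1 | intermediate
8 | (2S,3R)-3-[3,4-bis(benzyloxy)phenyl]-3-[3,5-bis(benzyloxy)phenoxy]-2-(tert-butyldimethylsilyloxy)propan-1-ol | OC[C@H](O[Si](C)(C)C(C)(C)C)[C@@H](c1ccc(OCc2ccccc2)c(OCc2ccccc2)c1)Oc1cc(OCc2ccccc2)cc(OCc2ccccc2)c1 | intermediate
9 | (2R,3R)-3-[3,4-bis(benzyloxy)phenyl]-3-[3,5-bis(benzyloxy)phenoxy]-2-(tert-butyldimethylsilyloxy)propanal | O=C[C@H](O[Si](C)(C)C(C)(C)C)[C@@H](c1ccc(OCc2ccccc2)c(OCc2ccccc2)c1)Oc1cc(OCc2ccccc2)cc(OCc2ccccc2)c1 | intermediate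
10 | (+)-catechin, (2R,3S) | O[C@H]1Cc2c(O)cc(O)cc2O[C@@H]1c1ccc(O)c(O)c1 | starting material
11 | 5,7,3',4'-tetra-O-benzyl-(+)-catechin | O[C@H]1Cc2c(OCc9ccccc9)cc(OCc9ccccc9)cc2O[C@@H]1c1ccc(OCc9ccccc9)c(OCc9ccccc9)c1 | intermediate
12 | 3,5,7,3',4'-penta-O-benzyl-(+)-catechin | c9ccccc9CO[C@H]1Cc2c(OCc9ccccc9)cc(OCc9ccccc9)cc2O[C@@H]1c1ccc(OCc9ccccc9)c(OCc9ccccc9)c1 | intermediate
13 | 8-bromo-3,5,7,3',4'-penta-O-benzyl-(+)-catechin | c9ccccc9CO[C@H]1Cc2c(OCc9ccccc9)cc(OCc9ccccc9)c(Br)c2O[C@@H]1c1ccc(OCc9ccccc9)c(OCc9ccccc9)c1 | intermediate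
14 | 8-lithio-3,5,7,3',4'-penta-O-benzylcatechin | c9ccccc9CO[C@H]1Cc2c(OCc9ccccc9)cc(OCc9ccccc9)c([Li])c2O[C@@H]1c1ccc(OCc9ccccc9)c(OCc9ccccc9)c1 | intermediate (not isolated)
15 | 8-[(2S,3R)-3-[3,4-bis(benzyloxy)phenyl]-3-[3,5-bis(benzyloxy)phenoxy]-1-hydroxy-2-(tert-butyldimethylsilyloxy)propyl]-3,5,7,3',4'-penta-O-benzylcatechin (both C1 carbinol epimers) | c9ccccc9CO[C@H]1Cc2c(OCc9ccccc9)cc(OCc9ccccc9)c(C(O)[C@H](O[Si](C)(C)C(C)(C)C)[C@@H](c3ccc(OCc9ccccc9)c(OCc9ccccc9)c3)Oc3cc(OCc9ccccc9)cc(OCc9ccccc9)c3)c2O[C@@H]1c1ccc(OCc9ccccc9)c(OCc9ccccc9)c1 | intermediate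
16 | [5,7,3',4'-tetra-O-benzyl-3-O-TBS-catechin]-(4α→8)-[3,5,7,3',4'-penta-O-benzylcatechin] | c9ccccc9CO[C@H]1Cc2c(OCc9ccccc9)cc(OCc9ccccc9)c([C@@H]3c4c(OCc9ccccc9)cc(OCc9ccccc9)cc4O[C@H](c4ccc(OCc9ccccc9)c(OCc9ccccc9)c4)[C@H]3O[Si](C)(C)C(C)(C)C)c2O[C@@H]1c1ccc(OCc9ccccc9)c(OCc9ccccc9)c1 | intermediate
17 | (−)-epicatechin, (2R,3R) | O[C@@H]1Cc2c(O)cc(O)cc2O[C@@H]1c1ccc(O)c(O)c1 | starting material
18 | 5,7,3',4'-tetra-O-benzyl-(−)-epicatechin | O[C@@H]1Cc2c(OCc9ccccc9)cc(OCc9ccccc9)cc2O[C@@H]1c1ccc(OCc9ccccc9)c(OCc9ccccc9)c1 | intermediate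
19 | 5,7,3',4'-tetra-O-benzyl-3-O-TBS-epicatechin | CC(C)(C)[Si](C)(C)O[C@@H]1Cc2c(OCc9ccccc9)cc(OCc9ccccc9)cc2O[C@@H]1c1ccc(OCc9ccccc9)c(OCc9ccccc9)c1 | intermediate
20 | 8-bromo-5,7,3',4'-tetra-O-benzyl-3-O-TBS-epicatechin | CC(C)(C)[Si](C)(C)O[C@@H]1Cc2c(OCc9ccccc9)cc(OCc9ccccc9)c(Br)c2O[C@@H]1c1ccc(OCc9ccccc9)c(OCc9ccccc9)c1 | intermediate
21 | 8-bromo-4β-(2-ethoxyethoxy)-5,7,3',4'-tetra-O-benzyl-3-O-TBS-epicatechin | CCOCCO[C@H]1c2c(OCc9ccccc9)cc(OCc9ccccc9)c(Br)c2O[C@H](c2ccc(OCc9ccccc9)c(OCc9ccccc9)c2)[C@@H]1O[Si](C)(C)C(C)(C)C | intermediate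
22 | [8-bromo-5,7,3',4'-tetra-O-benzyl-3-O-TBS-epicatechin]-(4β→8)-[5,7,3',4'-tetra-O-benzyl-3-O-TBS-catechin]-(4α→8)-[3,5,7,3',4'-penta-O-benzylcatechin] | c9ccccc9CO[C@H]1Cc2c(OCc9ccccc9)cc(OCc9ccccc9)c([C@@H]3c4c(OCc9ccccc9)cc(OCc9ccccc9)c([C@H]5c6c(OCc9ccccc9)cc(OCc9ccccc9)c(Br)c6O[C@H](c6ccc(OCc9ccccc9)c(OCc9ccccc9)c6)[C@@H]5O[Si](C)(C)C(C)(C)C)c4O[C@H](c4ccc(OCc9ccccc9)c(OCc9ccccc9)c4)[C@H]3O[Si](C)(C)C(C)(C)C)c2O[C@@H]1c1ccc(OCc9ccccc9)c(OCc9ccccc9)c1 | intermediate
23 | [3-O-TBS-epicatechin]-(4β→8)-[3-O-TBS-catechin]-(4α→8)-catechin | O[C@H]1Cc2c(O)cc(O)c([C@@H]3c4c(O)cc(O)c([C@H]5c6c(O)cc(O)cc6O[C@H](c6ccc(O)c(O)c6)[C@@H]5O[Si](C)(C)C(C)(C)C)c4O[C@H](c4ccc(O)c(O)c4)[C@H]3O[Si](C)(C)C(C)(C)C)c2O[C@@H]1c1ccc(O)c(O)c1 | intermediate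
24 | tris(cyclic phenylboronate) of 23 at the three 3',4'-catechols (ring A phenols and 3-OH of the bottom unit free) | O[C@H]1Cc2c(O)cc(O)c([C@@H]3c4c(O)cc(O)c([C@H]5c6c(O)cc(O)cc6O[C@H](c6ccc7OB(c8ccccc8)Oc7c6)[C@@H]5O[Si](C)(C)C(C)(C)C)c4O[C@H](c4ccc7OB(c8ccccc8)Oc7c4)[C@H]3O[Si](C)(C)C(C)(C)C)c2O[C@@H]1c1ccc7OB(c8ccccc8)Oc7c1 | intermediate (not isolated)
25 | 5,7-di-O-TBS derivative (all three units) of the tris(cyclic phenylboronate) 24 | O[C@H]1Cc2c(O[Si](C)(C)C(C)(C)C)cc(O[Si](C)(C)C(C)(C)C)c([C@@H]3c4c(O[Si](C)(C)C(C)(C)C)cc(O[Si](C)(C)C(C)(C)C)c([C@H]5c6c(O[Si](C)(C)C(C)(C)C)cc(O[Si](C)(C)C(C)(C)C)cc6O[C@H](c6ccc7OB(c8ccccc8)Oc7c6)[C@@H]5O[Si](C)(C)C(C)(C)C)c4O[C@H](c4ccc7OB(c8ccccc8)Oc7c4)[C@H]3O[Si](C)(C)C(C)(C)C)c2O[C@@H]1c1ccc7OB(c8ccccc8)Oc7c1 | intermediate (not isolated)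
26 | [5,7-di-O-TBS-3-O-TBS-epicatechin]-(4β→8)-[5,7-di-O-TBS-3-O-TBS-catechin]-(4α→8)-[5,7-di-O-TBS-catechin], three catechols and 3-OH of the bottom unit free | O[C@H]1Cc2c(O[Si](C)(C)C(C)(C)C)cc(O[Si](C)(C)C(C)(C)C)c([C@@H]3c4c(O[Si](C)(C)C(C)(C)C)cc(O[Si](C)(C)C(C)(C)C)c([C@H]5c6c(O[Si](C)(C)C(C)(C)C)cc(O[Si](C)(C)C(C)(C)C)cc6O[C@H](c6ccc(O)c(O)c6)[C@@H]5O[Si](C)(C)C(C)(C)C)c4O[C@H](c4ccc(O)c(O)c4)[C@H]3O[Si](C)(C)C(C)(C)C)c2O[C@@H]1c1ccc(O)c(O)c1 | intermediate
27 | [penta-O-TBS-epicatechin]-(4β→8)-[penta-O-TBS-catechin]-(4α→8)-[5,7,3',4'-tetra-O-TBS-catechin], 3-OH of the bottom unit free | O[C@H]1Cc2c(O[Si](C)(C)C(C)(C)C)cc(O[Si](C)(C)C(C)(C)C)c([C@@H]3c4c(O[Si](C)(C)C(C)(C)C)cc(O[Si](C)(C)C(C)(C)C)c([C@H]5c6c(O[Si](C)(C)C(C)(C)C)cc(O[Si](C)(C)C(C)(C)C)cc6O[C@H](c6ccc(O[Si](C)(C)C(C)(C)C)c(O[Si](C)(C)C(C)(C)C)c6)[C@@H]5O[Si](C)(C)C(C)(C)C)c4O[C@H](c4ccc(O[Si](C)(C)C(C)(C)C)c(O[Si](C)(C)C(C)(C)C)c4)[C@H]3O[Si](C)(C)C(C)(C)C)c2O[C@@H]1c1ccc(O[Si](C)(C)C(C)(C)C)c(O[Si](C)(C)C(C)(C)C)c1 | intermediate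
28 | 2-methoxybenzoic acid | COc1ccccc1C(O)=O | starting material
29 | 2-methoxycyclohexa-2,5-diene-1-carboxylic acid (racemic) | COC1=CCC=CC1C(O)=O | intermediate
30 | allyl 2-methoxycyclohexa-2,5-diene-1-carboxylate (racemic) | COC1=CCC=CC1C(=O)OCC=C | intermediate (not isolated)
31 | allyl 6-oxocyclohex-2-ene-1-carboxylate (racemic, keto–enol mixture) | O=C1CCC=CC1C(=O)OCC=C | intermediate
32 | allyl (1S)-1-hydroxy-6-oxocyclohex-2-ene-1-carboxylate | O=C1CCC=C[C@@]1(O)C(=O)OCC=C | intermediate
33 | allyl (1S)-1,6-bis(triethylsilyloxy)cyclohexa-2,5-diene-1-carboxylate | CC[Si](CC)(CC)OC1=CCC=C[C@@]1(O[Si](CC)(CC)CC)C(=O)OCC=C | intermediate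
34 | (1S)-1,6-bis(triethylsilyloxy)cyclohexa-2,5-diene-1-carboxylic acid | CC[Si](CC)(CC)OC1=CCC=C[C@@]1(O[Si](CC)(CC)CC)C(O)=O | intermediate
35 | (1S)-1,6-bis(triethylsilyloxy)cyclohexa-2,5-diene-1-carboxylic 2,4,6-trichlorobenzoic anhydride | CC[Si](CC)(CC)OC1=CCC=C[C@@]1(O[Si](CC)(CC)CC)C(=O)OC(=O)c1c(Cl)cc(Cl)cc1Cl | intermediate (not isolated)
36 | ester of 27 at O3 of the bottom unit with the (1S)-1,6-bis(triethylsilyloxy)cyclohexa-2,5-diene-1-carbonyl group | CC[Si](CC)(CC)OC1=CCC=C[C@@]1(O[Si](CC)(CC)CC)C(=O)O[C@H]1Cc2c(O[Si](C)(C)C(C)(C)C)cc(O[Si](C)(C)C(C)(C)C)c([C@@H]3c4c(O[Si](C)(C)C(C)(C)C)cc(O[Si](C)(C)C(C)(C)C)c([C@H]5c6c(O[Si](C)(C)C(C)(C)C)cc(O[Si](C)(C)C(C)(C)C)cc6O[C@H](c6ccc(O[Si](C)(C)C(C)(C)C)c(O[Si](C)(C)C(C)(C)C)c6)[C@@H]5O[Si](C)(C)C(C)(C)C)c4O[C@H](c4ccc(O[Si](C)(C)C(C)(C)C)c(O[Si](C)(C)C(C)(C)C)c4)[C@H]3O[Si](C)(C)C(C)(C)C)c2O[C@@H]1c1ccc(O[Si](C)(C)C(C)(C)C)c(O[Si](C)(C)C(C)(C)C)c1 | intermediate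
37 | epicatechin-(4β→8)-catechin-(4α→8)-catechin 3-O-[(1S)-1-hydroxy-6-oxocyclohex-2-ene-1-carboxylate] (ester on the bottom unit) | O=C1CCC=C[C@@]1(O)C(=O)O[C@H]1Cc2c(O)cc(O)c([C@@H]3c4c(O)cc(O)c([C@H]5c6c(O)cc(O)cc6O[C@H](c6ccc(O)c(O)c6)[C@@H]5O)c4O[C@H](c4ccc(O)c(O)c4)[C@H]3O)c2O[C@@H]1c1ccc(O)c(O)c1 | target

## Step count and least certain steps

Total number of steps: 27. Longest linear sequence: 15 steps, from caffeic acid 1 (steps 1–7, 11, 12, 17, 18, 19, 20, 26, 27).

**Step 12 (key step).** The most likely failure is incomplete facial control in the ring closure, giving some 3,4-cis isomer, or diversion of the cation by loss of the C3 proton or a 1,2-hydride shift before the arene arrives; the acyclic cation has conformational freedom that a flavan C4 cation lacks. The fallback sets out from 11 and returns at 16 by making the same interflavan bond in the classical direction. Compound 11 is silylated at O3 (TBSOTf, 2,6-lutidine) to 5,7,3',4'-tetra-O-benzyl-3-O-TBS-catechin F1. F1 is oxidised at C4 with 2,3-dichloro-5,6-dicyano-1,4-benzoquinone in the presence of 2-ethoxyethanol to the 4-(2-ethoxyethoxy) derivative F2. F2 is condensed with an excess of 12 under TMSOTf at −78 °C; C8 of 12 should attack the C4 cation anti to the 3-silyloxy group and give 16.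

**Step 23.** The most likely failure is insufficient enantioselectivity, because this dienolisable six-membered keto ester lies outside the best-behaved substrates of the method; migration of the double bond into conjugation followed by nucleophilic epoxidation is a second risk. The fallback sets out from 31 and returns at 32. Compound 31 is hydroxylated without stereocontrol by dimethyldioxirane in acetone to racemic allyl 1-hydroxy-6-oxocyclohex-2-ene-1-carboxylate F3, and the enantiomers of F3 are separated by preparative chromatography on a chiral stationary phase; the S enantiomer is 32.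

**Step 26.** The most likely failure is slow acylation, because a hindered secondary alcohol meets an α-quaternary acid, together with protodesilylation of the enol ether of 34 before coupling, which would expose the β-keto acid to decarboxylation. The fallback sets out from 27 and 29 and returns at 37, building the acyl group on the trimer from the small, stable acid. Compound 27 is esterified with 29 (dicyclohexylcarbodiimide, DMAP) to the 2-methoxycyclohexa-2,5-diene-1-carboxylate F4. Mild aqueous acid (oxalic acid, THF–H2O) hydrolyses the enol ether of F4 to the β-keto ester F5. The cinchona-catalysed hydroxylation of step 23 is applied to F5 to give the (1S)-1-hydroxy-6-oxocyclohex-2-ene-1-carboxylate F6, the catalyst, chosen for this configuration, overriding the remote chirality of the trimer. HF·pyridine as in step 27 converts F6 into 37.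

**Step 19.** The most likely failure is incomplete masking or loss of a boronate during the silylation, so that catechol hydroxyls are exposed to base and partly oxidised, together with slow silylation of the ring A phenols that flank the interflavan bonds. Silylation of a catechol hydroxyl at this stage is harmless in itself, because step 20 silylates every phenol that is left. The fallback sets out from 23 and returns at 27 without masking and without the stop at 26: all twelve phenols are silylated in one operation with a large excess of TBSCl and imidazole in rigorously degassed DMF, relying only on the rate difference between phenols and the hindered secondary hydroxyl; this detour passes through no compound outside the compound list (F0).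

**Step 4.** The most likely failure is loss of regiochemical integrity: the free epoxy alcohol carries its own nucleophile and can migrate its epoxide or open a second molecule, so attack at C1 or oligomers would result. The fallback sets out from 4 and returns at 7. Compound 4 is silylated (TBSCl, imidazole) to tert-butyl{[(2S,3S)-3-[3,4-bis(benzyloxy)phenyl]oxiran-2-yl]methoxy}dimethylsilane F7. F7 is opened with 5 and Cs2CO3 in DMF at the benzylic carbon with inversion to (2S,3R)-3-[3,4-bis(benzyloxy)phenyl]-3-[3,5-bis(benzyloxy)phenoxy]-1-(tert-butyldimethylsilyloxy)propan-2-ol F8. Silylation of F8 with TBSOTf and 2,6-lutidine gives 7; a silyl shift between O1 and O2 during the opening would not matter, since both hydroxyls end up silylated.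

## Further compounds

F1 | step 12 | 5,7,3',4'-tetra-O-benzyl-3-O-TBS-catechin | CC(C)(C)[Si](C)(C)O[C@H]1Cc2c(OCc9ccccc9)cc(OCc9ccccc9)cc2O[C@@H]1c1ccc(OCc9ccccc9)c(OCc9ccccc9)c1
F2 | step 12 | 4-(2-ethoxyethoxy)-5,7,3',4'-tetra-O-benzyl-3-O-TBS-catechin (C4 epimers) | CCOCCOC1c2c(OCc9ccccc9)cc(OCc9ccccc9)cc2O[C@H](c2ccc(OCc9ccccc9)c(OCc9ccccc9)c2)[C@H]1O[Si](C)(C)C(C)(C)C
F3 | step 23 | racemic allyl 1-hydroxy-6-oxocyclohex-2-ene-1-carboxylate | O=C1CCC=CC1(O)C(=O)OCC=C
F4 | step 26 | ester of 27 at O3 of the bottom unit with 2-methoxycyclohexa-2,5-diene-1-carboxylic acid (epimers at the acyl C1) | COC1=CCC=CC1C(=O)O[C@H]1Cc2c(O[Si](C)(C)C(C)(C)C)cc(O[Si](C)(C)C(C)(C)C)c([C@@H]3c4c(O[Si](C)(C)C(C)(C)C)cc(O[Si](C)(C)C(C)(C)C)c([C@H]5c6c(O[Si](C)(C)C(C)(C)C)cc(O[Si](C)(C)C(C)(C)C)cc6O[C@H](c6ccc(O[Si](C)(C)C(C)(C)C)c(O[Si](C)(C)C(C)(C)C)c6)[C@@H]5O[Si](C)(C)C(C)(C)C)c4O[C@H](c4ccc(O[Si](C)(C)C(C)(C)C)c(O[Si](C)(C)C(C)(C)C)c4)[C@H]3O[Si](C)(C)C(C)(C)C)c2O[C@@H]1c1ccc(O[Si](C)(C)C(C)(C)C)c(O[Si](C)(C)C(C)(C)C)c1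
F5 | step 26 | ester of 27 at O3 of the bottom unit with 6-oxocyclohex-2-ene-1-carboxylic acid (epimers at the acyl C1, keto–enol mixture) | O=C1CCC=CC1C(=O)O[C@H]1Cc2c(O[Si](C)(C)C(C)(C)C)cc(O[Si](C)(C)C(C)(C)C)c([C@@H]3c4c(O[Si](C)(C)C(C)(C)C)cc(O[Si](C)(C)C(C)(C)C)c([C@H]5c6c(O[Si](C)(C)C(C)(C)C)cc(O[Si](C)(C)C(C)(C)C)cc6O[C@H](c6ccc(O[Si](C)(C)C(C)(C)C)c(O[Si](C)(C)C(C)(C)C)c6)[C@@H]5O[Si](C)(C)C(C)(C)C)c4O[C@H](c4ccc(O[Si](C)(C)C(C)(C)C)c(O[Si](C)(C)C(C)(C)C)c4)[C@H]3O[Si](C)(C)C(C)(C)C)c2O[C@@H]1c1ccc(O[Si](C)(C)C(C)(C)C)c(O[Si](C)(C)C(C)(C)C)c1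
F6 | step 26 | ester of 27 at O3 of the bottom unit with (1S)-1-hydroxy-6-oxocyclohex-2-ene-1-carboxylic acid | O=C1CCC=C[C@@]1(O)C(=O)O[C@H]1Cc2c(O[Si](C)(C)C(C)(C)C)cc(O[Si](C)(C)C(C)(C)C)c([C@@H]3c4c(O[Si](C)(C)C(C)(C)C)cc(O[Si](C)(C)C(C)(C)C)c([C@H]5c6c(O[Si](C)(C)C(C)(C)C)cc(O[Si](C)(C)C(C)(C)C)cc6O[C@H](c6ccc(O[Si](C)(C)C(C)(C)C)c(O[Si](C)(C)C(C)(C)C)c6)[C@@H]5O[Si](C)(C)C(C)(C)C)c4O[C@H](c4ccc(O[Si](C)(C)C(C)(C)C)c(O[Si](C)(C)C(C)(C)C)c4)[C@H]3O[Si](C)(C)C(C)(C)C)c2O[C@@H]1c1ccc(O[Si](C)(C)C(C)(C)C)c(O[Si](C)(C)C(C)(C)C)c1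
F0 | step 19 | none | none
F7 | step 4 | tert-butyl{[(2S,3S)-3-[3,4-bis(benzyloxy)phenyl]oxiran-2-yl]methoxy}dimethylsilane | CC(C)(C)[Si](C)(C)OC[C@@H]1O[C@H]1c1ccc(OCc2ccccc2)c(OCc2ccccc2)c1
F8 | step 4 | (2S,3R)-3-[3,4-bis(benzyloxy)phenyl]-3-[3,5-bis(benzyloxy)phenoxy]-1-(tert-butyldimethylsilyloxy)propan-2-ol | CC(C)(C)[Si](C)(C)OC[C@H](O)[C@@H](c1ccc(OCc2ccccc2)c(OCc2ccccc2)c1)Oc1cc(OCc2ccccc2)cc(OCc2ccccc2)c1
A1 | alternative 1 | (E)-3,4-bis(benzyloxy)-2',4',6'-trihydroxychalcone | O=C(/C=C/c1ccc(OCc2ccccc2)c(OCc2ccccc2)c1)c1c(O)cc(O)cc1O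
A2 | alternative 1 | ethyl (E)-9-[3,4-bis(benzyloxy)phenyl]-3,5,7-trioxonon-8-enoate | CCOC(=O)CC(=O)CC(=O)CC(=O)/C=C/c1ccc(OCc2ccccc2)c(OCc2ccccc2)c1
A3 | alternative 2 | 5,7,3',4'-tetra-O-TBS-catechin 3-O-(syn-2-hydroxy-7-oxabicyclo[4.1.0]hept-3-ene-2-carboxylate) | [C@@H]12O[C@@H]1CC=C[C@@]2(O)C(=O)O[C@H]1Cc2c(O[Si](C)(C)C(C)(C)C)cc(O[Si](C)(C)C(C)(C)C)cc2O[C@@H]1c1ccc(O[Si](C)(C)C(C)(C)C)c(O[Si](C)(C)C(C)(C)C)c1
A4 | alternative 2 | 5,7,3',4'-tetra-O-TBS-catechin 3-O-(1-hydroxycyclohexa-2,5-diene-1-carboxylate) | OC1(C=CCC=C1)C(=O)O[C@H]1Cc2c(O[Si](C)(C)C(C)(C)C)cc(O[Si](C)(C)C(C)(C)C)cc2O[C@@H]1c1ccc(O[Si](C)(C)C(C)(C)C)c(O[Si](C)(C)C(C)(C)C)c1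
A5 | alternative 3 | 5,7,3',4'-tetra-O-TBS-catechin 3-O-[(S)-1-hydroxy-6-oxocyclohex-2-ene-1-carboxylate] | O=C1CCC=C[C@@]1(O)C(=O)O[C@H]1Cc2c(O[Si](C)(C)C(C)(C)C)cc(O[Si](C)(C)C(C)(C)C)cc2O[C@@H]1c1ccc(O[Si](C)(C)C(C)(C)C)c(O[Si](C)(C)C(C)(C)C)c1
A6 | alternative 3 | 5,7,3',4'-tetra-O-TBS-catechin 3-O-[2-(1-hydroxycyclopent-2-en-1-yl)-2-oxoacetate] (either carbinol configuration) | OC1(C=CCC1)C(=O)C(=O)O[C@H]1Cc2c(O[Si](C)(C)C(C)(C)C)cc(O[Si](C)(C)C(C)(C)C)cc2O[C@@H]1c1ccc(O[Si](C)(C)C(C)(C)C)c(O[Si](C)(C)C(C)(C)C)c1
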